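**Retrosynthetic overview**

- Final events: global hydrogenolysis of an octabenzyl ether. The upper C4–H (2,4-cis) comes from ionic hydrogenation of a C4 carbinol. The interflavan C4(upper)–C8(lower) bond comes from addition of the C8-lithiated lower flavan to an (S)-flavanone.
- Lower (epigallocatechin) unit: the 3-OH cis to the 2-aryl group comes from hydride reduction of a flavan-3-one. Ring C of that ketone is closed at C4–C4a by gold-catalysed alkyne oxidation and carbene arylation of an open-chain aryl propargyl ether (the alkyne becomes C3–C4, the ether is O1–C2).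
- Enabling feature: ring A of the lower unit is a phloroglucinol ring in which C4a is ortho to O1 and O5 and para to O7, and C4 is a methylene next to the oxygen-bearing C3. C4 can therefore be an α-keto carbene carbon caught by the most nucleophilic arene carbon, and the two ortho carbons of the 3,5-bis(benzyloxy)phenyl ether are equivalent, so only one closure is possible.
- The ether comes from Mitsunobu inversion of an (R)-aryl propargylic alcohol (asymmetric alkynylation of 3,4,5-tris(benzyloxy)benzaldehyde) with 3,5-bis(benzyloxy)phenol. The flavanone comes from asymmetric conjugate addition of an arylboronic acid to 7-(benzyloxy)chromone.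
- Ring order: rings A and B of both units and the upper pyranone ring are purchased. Lower ring C is the only ring made (key step), and the two halves are joined afterwards.

Key step: step 3

Assumption: the facial sense of the chiral ligands in steps 1 and 8 is assigned by analogy with the parent reactions of these catalyst systems; should either prove opposite on these substrates, the mirror-image ligand is to be used.

**Route**

Step 1
Reactants: 1 3,4,5-tris(benzyloxy)benzaldehyde; 2 ethynyltrimethylsilane
Product: 4 (R)-1-[3,4,5-tris(benzyloxy)phenyl]prop-2-yn-1-ol, via silylated alkynol 3 (not isolated)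
Conditions: Me2Zn, (R,R)-ProPhenol (10 mol %), Ph3P=O (20 mol %), toluene, 0 °C; H2O work-up; then K2CO3 (cat.), MeOH, rt
Reagents that add atoms: none
Why: Zinc–ProPhenol-catalysed enantioselective alkynylation of an aromatic aldehyde should deliver the zinc alkynylide to the Re face of the aldehyde inside the chiral dinuclear zinc pocket, which sets the carbinol centre, and the subsequent methanolysis of the C–Si bond frees the terminal alkyne without touching that centre.

Step 2
Reactants: 4 (R)-1-[3,4,5-tris(benzyloxy)phenyl]prop-2-yn-1-ol; 5 3,5-bis(benzyloxy)phenol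
Product: 6 (S)-1,3-bis(benzyloxy)-5-({1-[3,4,5-tris(benzyloxy)phenyl]prop-2-yn-1-yl}oxy)benzene
Conditions: PPh3, DIAD, toluene, −20 → 0 °C
Reagents that add atoms: none
Why: Mitsunobu etherification of an acidic phenol with a secondary propargylic alcohol should proceed by SN2 displacement of the oxyphosphonium group with inversion, turning the (R)-carbinol into the (S)-ether that carries the future C2 configuration, while the inductively withdrawing meta-benzyloxy groups and the cold, non-polar medium disfavour ionisation.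

Step 3
Reactants: 6 (S)-1,3-bis(benzyloxy)-5-({1-[3,4,5-tris(benzyloxy)phenyl]prop-2-yn-1-yl}oxy)benzene
Product: 7 (R)-5,7-bis(benzyloxy)-2-[3,4,5-tris(benzyloxy)phenyl]chroman-3-one
Conditions: (Me4tBuXPhos)AuNTf2 (5 mol %), 2,6-dichloropyridine N-oxide (2 equiv), ClCH2CH2Cl, rt, slow addition of 6
Reagents that add atoms: 2,6-dichloropyridine N-oxide, [O-][n+]1c(Cl)cccc1Cl
Why: Cationic monovalent gold activates the terminal alkyne, the N-oxide oxygen adds to the internal carbon (future C3) and N–O heterolysis expels 2,6-dichloropyridine to leave a catalyst-bound α-oxo gold carbene at the terminal carbon (future C4), which is attacked by the ortho carbon of the phloroglucinol ring (future C4a) before proton loss and protodeauration give the ketone. This is the known gold-catalysed oxidative cyclisation of aryl propargyl ethers to chroman-3-ones, an oxidative polarity reversal that lets the α-carbon of the C3 ketone (a natural donor) be joined to a donor arene carbon while the C3 oxygen is installed in the same operation. Ring C closes in the six-membered mode by intramolecular electrophilic aromatic substitution, the arene carbon attacking the carbene carbon so that both former alkyne carbons lie in the new ring. No new stereocentre is formed; no bond to C2 changes and its configuration from step 2 should be carried over, the only base present being the very weakly basic 2,6-dichloropyridine. The step needs oxidation of the gold–alkyne complex to outrun direct hydroarylation and needs the carbene to be taken by ring A and not by ring B or by a second N-oxide; the bulky biaryl phosphine, excess N-oxide and slow substrate addition serve the first, and the second is secured by C4a being ortho/para to three oxygens and reachable through a six-membered transition state, while the equivalence of the two ortho positions of the 3,5-bis(benzyloxy)phenoxy group allows only one regioisomer.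

Step 4
Reactants: 7 (R)-5,7-bis(benzyloxy)-2-[3,4,5-tris(benzyloxy)phenyl]chroman-3-one
Product: 8 (2R,3R)-5,7-bis(benzyloxy)-2-[3,4,5-tris(benzyloxy)phenyl]chroman-3-ol
Conditions: LiBH(s-Bu)3, THF, −78 °C; then H2O
Reagents that add atoms: none
Why: Substrate-controlled ketone reduction with a bulky trialkylborohydride should attack C3 along the equatorial direction of the half-chair in which the C2 aryl group is pseudo-equatorial, placing the new hydroxyl axial and cis to the aryl group (3R), as is usual for flavan-3-ones.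

Step 5
Reactants: 8 (2R,3R)-5,7-bis(benzyloxy)-2-[3,4,5-tris(benzyloxy)phenyl]chroman-3-ol
Product: 9 (2R,3R)-3,5,7-tris(benzyloxy)-2-[3,4,5-tris(benzyloxy)phenyl]chromane
Conditions: NaH, BnBr, DMF, 0 °C → rt
Reagents that add atoms: benzyl bromide, BrCc1ccccc1
Why: Williamson etherification of the secondary alkoxide protects the 3-OH against the organolithium chemistry of step 9 with a group that leaves in the final hydrogenolysis, and no stereocentre is affected.

Step 6
Reactants: 9 (2R,3R)-3,5,7-tris(benzyloxy)-2-[3,4,5-tris(benzyloxy)phenyl]chromane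
Product: 10 (2R,3R)-3,5,7-tris(benzyloxy)-8-bromo-2-[3,4,5-tris(benzyloxy)phenyl]chromane
Conditions: NBS, CH2Cl2, −40 °C
Reagents that add atoms: N-bromosuccinimide, O=C1CCC(=O)N1Br
Why: Electrophilic aromatic bromination of a 5,7-di-O-benzyl flavan should take place at C8, which is flanked by the ring oxygen and one benzyloxy group and is less hindered than C6 between two benzyloxy groups, the known regiochemistry for this substitution pattern.

Step 7
Reactants: 11 7-hydroxy-4H-chromen-4-one
Product: 12 7-(benzyloxy)-4H-chromen-4-one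
Conditions: BnBr, K2CO3, DMF, rt
Reagents that add atoms: benzyl bromide, BrCc1ccccc1
Why: Williamson etherification of the acidic vinylogous-acid phenol is a routine protection that creates no stereocentre.

Step 8
Reactants: 12 7-(benzyloxy)-4H-chromen-4-one; 13 [4-(benzyloxy)phenyl]boronic acid
Product: 14 (S)-7-(benzyloxy)-2-[4-(benzyloxy)phenyl]chroman-4-one
Conditions: Pd(OCOCF3)2 (5 mol %), (R)-t-BuPyOX (6 mol %), NH4PF6 (30 mol %), H2O (5 equiv), ClCH2CH2Cl, 60 °C
Reagents that add atoms: none
Why: Asymmetric conjugate addition of an arylboronic acid to a chromone under divalent palladium/pyridine-oxazoline catalysis should add the aryl–palladium species across C2=C3 on the enone face left open by the tert-butyl group of the ligand and protonate the palladium enolate, setting C2 as (S) under base-free conditions that do not open the flavanone.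

Step 9
Reactants: 10 (2R,3R)-3,5,7-tris(benzyloxy)-8-bromo-2-[3,4,5-tris(benzyloxy)phenyl]chromane; 14 (S)-7-(benzyloxy)-2-[4-(benzyloxy)phenyl]chroman-4-one
Product: 16 (2S)-7-(benzyloxy)-2-[4-(benzyloxy)phenyl]-4-{(2R,3R)-3,5,7-tris(benzyloxy)-2-[3,4,5-tris(benzyloxy)phenyl]chroman-8-yl}chroman-4-ol (both C4 epimers), via aryllithium 15 (not isolated)
Conditions: n-BuLi, THF, −78 °C; then 14 premixed with LaCl3·2LiCl in THF, −78 → −40 °C; then H2O
Reagents that add atoms: n-butyllithium, [Li]CCCC (supplies the lithium of intermediate 15 only)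
Why: Bromine–lithium exchange followed by lanthanum-assisted 1,2-addition of the aryllithium to the ketone should form the interflavan C4–C8 bond with the regiochemistry fixed by the bromide, and the new carbinol centre may form as a mixture because it is ionised in step 10.

Step 10
Reactants: 16 (2S)-7-(benzyloxy)-2-[4-(benzyloxy)phenyl]-4-{(2R,3R)-3,5,7-tris(benzyloxy)-2-[3,4,5-tris(benzyloxy)phenyl]chroman-8-yl}chroman-4-ol
Product: 17 (2R,3R)-3,5,7-tris(benzyloxy)-8-{(2S,4S)-7-(benzyloxy)-2-[4-(benzyloxy)phenyl]chroman-4-yl}-2-[3,4,5-tris(benzyloxy)phenyl]chromane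
Conditions: Et3SiH, CF3CO2H, CH2Cl2, −78 → −20 °C
Reagents that add atoms: none
Why: Ionic hydrogenation: the doubly benzylic tertiary alcohol ionises to a 4-arylflavan-4-yl cation stabilised by the para 7-benzyloxy group, and silane hydride should enter axially on the envelope whose C2 aryl group is pseudo-equatorial, leaving the C4 aryl group equatorial and cis to the C2 aryl group (4S) under control of the C2 centre, which is also the more stable arrangement.

Step 11
Reactants: 17 (2R,3R)-3,5,7-tris(benzyloxy)-8-{(2S,4S)-7-(benzyloxy)-2-[4-(benzyloxy)phenyl]chroman-4-yl}-2-[3,4,5-tris(benzyloxy)phenyl]chromane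
Product: 18 (2R,3R)-8-[(2S,4S)-7-hydroxy-2-(4-hydroxyphenyl)chroman-4-yl]-2-(3,4,5-trihydroxyphenyl)chromane-3,5,7-triol
Conditions: H2 (1 atm), Pd(OH)2/C, THF/MeOH, rt, work-up under argon
Reagents that add atoms: none
Why: Heterogeneous hydrogenolysis should cleave all eight O-benzyl groups, while the cyclic benzylic C2–O1 bonds and the interflavan bond are expected to survive as they do in debenzylations of other flavans, so no stereocentre is touched.

**Compound list**

1 | 3,4,5-tris(benzyloxy)benzaldehyde | O=Cc1cc(OCc2ccccc2)c(OCc2ccccc2)c(OCc2ccccc2)c1 | starting material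
2 | ethynyltrimethylsilane | C#C[Si](C)(C)C | starting material
3 | (S)-1-[3,4,5-tris(benzyloxy)phenyl]-3-(trimethylsilyl)prop-2-yn-1-ol | O[C@@H](c1cc(OCc2ccccc2)c(OCc2ccccc2)c(OCc2ccccc2)c1)C#C[Si](C)(C)C | intermediate
4 | (R)-1-[3,4,5-tris(benzyloxy)phenyl]prop-2-yn-1-ol | O[C@@H](c1cc(OCc2ccccc2)c(OCc2ccccc2)c(OCc2ccccc2)c1)C#C | intermediate
5 | 3,5-bis(benzyloxy)phenol | Oc1cc(OCc2ccccc2)cc(OCc2ccccc2)c1 | starting material
6 | (S)-1,3-bis(benzyloxy)-5-({1-[3,4,5-tris(benzyloxy)phenyl]prop-2-yn-1-yl}oxy)benzene | c1c(OCc2ccccc2)cc(OCc2ccccc2)cc1O[C@H](c1cc(OCc2ccccc2)c(OCc2ccccc2)c(OCc2ccccc2)c1)C#C | intermediate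
7 | (R)-5,7-bis(benzyloxy)-2-[3,4,5-tris(benzyloxy)phenyl]chroman-3-one | c1c(OCc3ccccc3)cc(OCc3ccccc3)c2c1O[C@H](c1cc(OCc3ccccc3)c(OCc3ccccc3)c(OCc3ccccc3)c1)C(=O)C2 | intermediate
8 | (2R,3R)-5,7-bis(benzyloxy)-2-[3,4,5-tris(benzyloxy)phenyl]chroman-3-ol | c1c(OCc3ccccc3)cc(OCc3ccccc3)c2c1O[C@H](c1cc(OCc3ccccc3)c(OCc3ccccc3)c(OCc3ccccc3)c1)[C@H](O)C2 | intermediate
9 | (2R,3R)-3,5,7-tris(benzyloxy)-2-[3,4,5-tris(benzyloxy)phenyl]chromane | c1c(OCc3ccccc3)cc(OCc3ccccc3)c2c1O[C@H](c1cc(OCc3ccccc3)c(OCc3ccccc3)c(OCc3ccccc3)c1)[C@H](OCc1ccccc1)C2 | intermediate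
10 | (2R,3R)-3,5,7-tris(benzyloxy)-8-bromo-2-[3,4,5-tris(benzyloxy)phenyl]chromane | Brc1c(OCc3ccccc3)cc(OCc3ccccc3)c2c1O[C@H](c1cc(OCc3ccccc3)c(OCc3ccccc3)c(OCc3ccccc3)c1)[C@H](OCc1ccccc1)C2 | intermediate
11 | 7-hydroxy-4H-chromen-4-one | O=c1ccoc2cc(O)ccc12 | starting material
12 | 7-(benzyloxy)-4H-chromen-4-one | O=c1ccoc2cc(OCc3ccccc3)ccc12 | intermediate
13 | [4-(benzyloxy)phenyl]boronic acid | OB(O)c1ccc(OCc2ccccc2)cc1 | starting material
14 | (S)-7-(benzyloxy)-2-[4-(benzyloxy)phenyl]chroman-4-one | C(c1ccccc1)Oc1ccc([C@@H]2CC(=O)c3ccc(OCc4ccccc4)cc3O2)cc1 | intermediate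
15 | [(2R,3R)-3,5,7-tris(benzyloxy)-2-(3,4,5-tris(benzyloxy)phenyl)chroman-8-yl]lithium | [Li]c1c(OCc3ccccc3)cc(OCc3ccccc3)c2c1O[C@H](c1cc(OCc3ccccc3)c(OCc3ccccc3)c(OCc3ccccc3)c1)[C@H](OCc1ccccc1)C2 | intermediate
16 | (2S)-7-(benzyloxy)-2-[4-(benzyloxy)phenyl]-4-{(2R,3R)-3,5,7-tris(benzyloxy)-2-[3,4,5-tris(benzyloxy)phenyl]chroman-8-yl}chroman-4-ol (C4 epimers) | C(c1ccccc1)Oc1ccc([C@@H]2CC(O)(c3c(OCc5ccccc5)cc(OCc5ccccc5)c4c3O[C@H](c3cc(OCc5ccccc5)c(OCc5ccccc5)c(OCc5ccccc5)c3)[C@H](OCc3ccccc3)C4)c3ccc(OCc4ccccc4)cc3O2)cc1 | intermediate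
17 | (2R,3R)-3,5,7-tris(benzyloxy)-8-{(2S,4S)-7-(benzyloxy)-2-[4-(benzyloxy)phenyl]chroman-4-yl}-2-[3,4,5-tris(benzyloxy)phenyl]chromane | C(c1ccccc1)Oc1ccc([C@@H]2C[C@H](c3c(OCc5ccccc5)cc(OCc5ccccc5)c4c3O[C@H](c3cc(OCc5ccccc5)c(OCc5ccccc5)c(OCc5ccccc5)c3)[C@H](OCc3ccccc3)C4)c3ccc(OCc4ccccc4)cc3O2)cc1 | intermediate
18 | (2R,3R)-8-[(2S,4S)-7-hydroxy-2-(4-hydroxyphenyl)chroman-4-yl]-2-(3,4,5-trihydroxyphenyl)chromane-3,5,7-triol | Oc1ccc([C@@H]2C[C@H](c3c(O)cc(O)c4c3O[C@H](c3cc(O)c(O)c(O)c3)[C@H](O)C4)c3ccc(O)cc3O2)cc1 | target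

**Step count and risks**

Total step count: 11. Longest linear sequence: 9 steps (steps 1, 2, 3, 4, 5, 6, 9, 10, 11).

Steps most likely to fail:

Step 3. The gold–alkyne complex may be consumed by direct hydroarylation before it is oxidised. The carbene may be diverted to the ortho carbon of ring B or to a second N-oxide. Enolisation of the ketone may erode the C2 configuration. The fallback sets out from 6 and avoids the carbene: treatment of 6 with (JohnPhos)Au(MeCN)SbF6 in CH2Cl2 without oxidant should close the same C4–C4a bond by 6-endo hydroarylation to give (S)-5,7-bis(benzyloxy)-2-[3,4,5-tris(benzyloxy)phenyl]-2H-chromene F1. Hydroboration–oxidation (BH3·THF; then NaOH, H2O2) on the face away from the C2 aryl group should give (2R,3S)-5,7-bis(benzyloxy)-2-[3,4,5-tris(benzyloxy)phenyl]chroman-3-ol F2. Dess–Martin oxidation then returns to the route at 7.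

Step 9. The hindered, basic aryllithium may enolise the flavanone, with ring opening to the chalcone, instead of adding to the carbonyl group. The fallback reverses the polarity of the union and sets out from 14 and 9 (before bromination): NaBH4 reduction of 14 in MeOH/THF should give (2S,4S)-7-(benzyloxy)-2-[4-(benzyloxy)phenyl]chroman-4-ol F3. Ionisation of F3 with TMSOTf in CH2Cl2 at −78 °C in the presence of excess 9 should alkylate C8 of 9 in a Friedel–Crafts reaction. This is expected to give 17 together with its C4 epimer, which is removed by chromatography, and the route is rejoined at 17.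

Step 10. Hydride delivery to the crowded cation may show poor facial selectivity, or the cation may stall at the elimination product. The fallback sets out from 16: deliberate dehydration with pyridinium p-toluenesulfonate in toluene at 60 °C should give (2R,3R)-3,5,7-tris(benzyloxy)-8-{(2S)-7-(benzyloxy)-2-[4-(benzyloxy)phenyl]-2H-chromen-4-yl}-2-[3,4,5-tris(benzyloxy)phenyl]chromane F4. Heterogeneous hydrogenation of F4 (H2, Pd(OH)2/C, THF/MeOH) should add hydrogen to C3=C4 on the face away from the C2 aryl group and cleave the benzyl ethers in the same operation, arriving directly at 18.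

**Further compounds**

F1 | step 3 | (S)-5,7-bis(benzyloxy)-2-[3,4,5-tris(benzyloxy)phenyl]-2H-chromene | c1c(OCc3ccccc3)cc(OCc3ccccc3)c2c1O[C@H](c1cc(OCc3ccccc3)c(OCc3ccccc3)c(OCc3ccccc3)c1)C=C2
F2 | step 3 | (2R,3S)-5,7-bis(benzyloxy)-2-[3,4,5-tris(benzyloxy)phenyl]chroman-3-ol | c1c(OCc3ccccc3)cc(OCc3ccccc3)c2c1O[C@H](c1cc(OCc3ccccc3)c(OCc3ccccc3)c(OCc3ccccc3)c1)[C@@H](O)C2
F3 | step 9 | (2S,4S)-7-(benzyloxy)-2-[4-(benzyloxy)phenyl]chroman-4-ol | C(c1ccccc1)Oc1ccc([C@@H]2C[C@H](O)c3ccc(OCc4ccccc4)cc3O2)cc1
F4 | step 10 | (2R,3R)-3,5,7-tris(benzyloxy)-8-{(2S)-7-(benzyloxy)-2-[4-(benzyloxy)phenyl]-2H-chromen-4-yl}-2-[3,4,5-tris(benzyloxy)phenyl]chromane | C(c1ccccc1)Oc1ccc([C@@H]2C=C(c3c(OCc5ccccc5)cc(OCc5ccccc5)c4c3O[C@H](c3cc(OCc5ccccc5)c(OCc5ccccc5)c(OCc5ccccc5)c3)[C@H](OCc3ccccc3)C4)c3ccc(OCc4ccccc4)cc3O2)cc1
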